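Atom labels used throughout: ring A is the quinone, C1–C6 (C1 and C4 carbonyls, OH on C2, side chain on C3, OMe on C5, H on C6). The tether is C1'–C5' (C1' on C3, C2'=C3', methyl on C3', C5' on C1''). Ring B is the cyclohexene, C1''–C6'' (C1'' quaternary, C2'' CHMe, C3''=C4'').

## Analysis of the target

Metachromin C (C22H30O4) consists of ring A, a 2-hydroxy-5-methoxy-1,4-benzoquinone, a five-carbon tether C1'–C5' attached at C3 with an E-trisubstituted olefin C2'=C3', and ring B, a 1,2,3-trimethylcyclohex-3-ene joined to C5' through its quaternary carbon C1''. The only stereocentres are the quaternary C1'' (R) and the neighbouring tertiary, allylic C2'' (S); the methyl groups on C1'' and C2'' are trans, so the C2'' methyl is cis to the tether. Ring B carries no heteroatom, so apart from the C3''=C4'' double bond there is no handle near the stereocentres, and the pair is best set, in the relative and the absolute sense, while the ring is made. The feature on which the plan rests is that ring B is a cyclohexene with its double bond at C3''=C4'', the stereogenic pair at C1''/C2'' and one methyl on each of C1'', C2'' and C3''. This is the retron of a [4+2] cycloaddition in which C1'' and C6'' come from a 1,1-disubstituted dienophile and C2''–C5'' from a 1,2-dimethylbutadiene. Ring A is a vinylogous acid and a redox-active Michael acceptor, sensitive to base, nucleophiles and reductants, and its C2 hydroxyl can add to the C2'=C3' olefin under acid, so it should be unveiled last. Further demands are the E geometry of C2'=C3', which is skipped relative to ring A and must not move into conjugation, and the differentiation of the two oxygen substituents of ring A. The difficulty therefore sits in two places: the enantioselective construction of the C1''/C2'' pair in an unfunctionalised ring, and a union of the halves that fixes the olefin geometry without a long linear chain extension.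

## Retrosynthetic reasoning

14 to 13: the C2 hydroxyl is traced back to a methyl ether, so that ring A travels as the 2,5-dimethoxyquinone 13. The two vinylogous esters of 13 differ only in their neighbours: the C2 methoxy group is wedged between the C1 carbonyl and the side chain, while the C5 methoxy group has C6–H beside it. The forward step must hydrolyse the hindered, less conjugated one only.

13 to 12: the quinone is taken back to the tetramethoxyarene 12 by oxidative demethylation. The arene tolerates organolithium, zirconium, boron and palladium chemistry, and its 2,3,5,6-tetramethoxyphenyl group has a mirror plane through the substituted carbon, so both para pairs of methoxy groups lead to the same para-quinone.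

12 to 4 and 10: the tether is cut at C3'–C4' (sp2–sp3) and not at the customary aryl–C1' bond. This cut turns C4' into an alkylborane (11) that comes from the vinyl group of 4 by anti-Markovnikov hydroboration, so ring B never needs chain extension by functional group interconversion. The C2'=C3' geometry is decided beforehand on the small achiral iodide 10 and is transferred with retention in an alkyl–alkenyl cross-coupling. Both halves are two steps from commercial compounds.

10 to 8 to 5 and 6: the E-alkenyl iodide comes from the internal alkyne 8 by syn hydrometalation with a zirconium hydride (alkenylzirconium 9) and iodinolysis; the metal has to settle on the methyl-bearing alkyne carbon. Alkyne 8 is the product of alkylating the aryllithium 7, formed from 5 by deprotonation between two methoxy groups, with the propargylic bromide 6.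

4 to 3: C4' is added by methylenation of the aldehyde 3, whose formyl carbon becomes C5'. The aldehyde is not enolisable, so C1'' and C2'' are safe.

3 to 1 and 2: ring B is cut at C1''–C2'' and C5''–C6''. In the forward direction a single enantioselective cycloaddition of the diene 1 to the enal 2 has to form the ring, place the double bond at C3''=C4'', and set C1'' (catalyst control) and C2'' (endo topology and E-diene geometry). This cut is preferred because no other one creates both stereocentres together, and because it reduces ring B to two achiral commodity chemicals.

## Alternatives that were turned down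

Alternative 1: the textbook route cuts the aryl–C1' bond. The aryllithium 7 would be alkylated with the allylic bromide A1 to give 12. A1 would be built linearly from the cyclohexanone A2, itself the product of a copper-catalysed asymmetric conjugate addition of a butenyl nucleophile to a β-methylcyclohexenone with methylation of the enolate. A2 would then need enol triflate formation and methyl coupling, oxidative chain extension and an olefination before A1 is reached. It was turned down for three reasons:
- C2'' in A2 is created by alkylation next to a quaternary carbon whose two substituents (methyl and a primary alkyl chain) are nearly the same size, so there is neither a kinetic facial bias nor a thermodynamic bias after epimerisation.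
- The C2'=C3' geometry would come from an olefination of a methyl ketone, which gives E/Z mixtures.
- The sequence is about twelve linear steps, with the allylic halide of the most valuable material used in the last C–C bond formation.

Alternative 2: ring A itself is closed last. The cyclobutenedione A3, carrying the complete side chain, would take up a 2-methoxyvinyl organolithium at the carbonyl next to the alkoxy-bearing carbon to give the cyclobutenone A4. Thermolysis of A4 (4π opening to a dienylketene, 6π closure, tautomerisation), oxidation in air and acid cleavage of the tert-butyl ether would give 14 with the OH/OMe pattern fixed by connectivity. It was turned down for three reasons: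
- The side chain is allylic, and an allylic organometallic adds to a squarate carbonyl through its γ-terminus to give the branched isomer, so A3 would need a tin-based coupling instead.
- The annulation does nothing for C1''/C2''; the whole side chain must still be made, and ring A then costs four steps instead of two.
- The hot dienylketene carries a skipped olefin close by, which invites intramolecular side reactions.

Alternative 3: ring B is made by ring contraction, cutting only C1''–C2''. The silyl ketene acetal of the δ-lactone A5 would undergo an Ireland–Claisen rearrangement. The temporary lactone ring fixes the enolate geometry and forces a boat transition state, so the single carbinol centre of A5 would be relayed into both stereocentres of the acid A6, and the regiochemistry is dictated by connectivity. It was turned down on step economy: A5 needs about four steps (acylation, asymmetric ketone reduction, lactonisation, α-methylation), and A6 must then be reduced and re-oxidised to reach 3. That is seven or more operations for what the cycloaddition does in one.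

Key step: step 1

Assumption: commercial 3-methylpenta-1,3-diene is an E/Z mixture and is used as such in excess; only the E isomer 1 can reach the s-cis conformation and react.

Assumption: the catalyst antipode written in step 1 is the one expected from the formyl C–H···O binding model for 2-substituted acroleins; if the sense turns out opposite, the mirror-image catalyst from the equally available (R)-prolinol is used.

## Route

Step 1
Reactants: 1 (E)-3-methylpenta-1,3-diene; 2 methacrolein (2-methylprop-2-enal)
Product: 3 (1S,2R)-1,2,3-trimethylcyclohex-3-ene-1-carbaldehyde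
Conditions: (S)-3,3-diphenyl-1-(o-tolyl)tetrahydro-1H,3H-pyrrolo[1,2-c][1,3,2]oxazaborole (10 mol%), Tf2NH (8 mol%), CH2Cl2, −78 → −40 °C; 1 as commercial E/Z mixture (3 equiv)
Reagents that add atoms: none
Why: Concerted, asynchronous [4+2] cycloaddition (Diels–Alder reaction) of s-cis 1 with 2, which is held s-trans on the boron of the protonated oxazaborolidine by coordination of the carbonyl oxygen and a formyl C–H···O contact, while an aryl group of the catalyst blocks one face. The closest known reaction type is the oxazaborolidinium-catalysed Diels–Alder reaction of 2-substituted acroleins with acyclic alkyl- and silyloxy-substituted dienes. Ring B is closed by an intermolecular suprafacial–suprafacial six-ring cycloaddition that forms C1''–C2'' and C5''–C6'' and leaves the double bond at C3''=C4''. C1'' is set by the catalyst: the diene has to add to the Re face at C2 of 2 (priorities CHO > CH2 > CH3). C2'' follows from the E geometry of 1 and the endo position of the formyl group, which together put the C2'' methyl cis to CHO and trans to the C1'' methyl. The step needs "ortho" regioselectivity with respect to the terminal methyl of 1; it is expected because the unsubstituted diene terminus is less hindered and carries the larger HOMO coefficient, so it bonds first to the β-carbon of activated 2, while the internal methyl opposes this only weakly. Endo selectivity is expected because with an acyclic diene the α-methyl of 2 meets no bridging methylene in the exo position, unlike in additions to cyclopentadiene. The Z isomer of the commercial diene cannot reach the s-cis conformation and stays behind.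

Step 2
Reactants: 3 (1S,2R)-1,2,3-trimethylcyclohex-3-ene-1-carbaldehyde
Product: 4 (1R,2R)-1-ethenyl-1,2,3-trimethylcyclohex-3-ene
Conditions: Ph3PCH3Br, KOtBu, THF, 0 °C → rt; pentane work-up (volatile product)
Reagents that add atoms: methyltriphenylphosphonium bromide, C[P+](c1ccccc1)(c1ccccc1)c1ccccc1.[Br-]
Why: Wittig methylenation of a hindered but non-enolisable aldehyde; the formyl carbon becomes C5' and the new CH2 becomes C4'. No stereocentre can epimerise because C1'' is quaternary (the change of descriptor at C1'' is only a change of CIP priorities).

Step 3
Reactants: 5 1,2,4,5-tetramethoxybenzene; 6 1-bromobut-2-yne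
Product: 8 3-(but-2-yn-1-yl)-1,2,4,5-tetramethoxybenzene, via aryllithium 7 (not isolated)
Conditions: n-BuLi, TMEDA, THF, 0 °C → rt; then 6, −78 → 0 °C
Reagents that add atoms: none
Why: Directed ortho-lithiation between two methoxy groups (5 has only one kind of ring hydrogen), then SN2 alkylation of the hard aryllithium at the primary propargylic bromide. Copper is left out on purpose so that SN2' attack at the methyl-bearing alkyne carbon (allene formation) is not promoted.

Step 4
Reactants: 8 3-(but-2-yn-1-yl)-1,2,4,5-tetramethoxybenzene
Product: 10 3-[(2E)-3-iodobut-2-en-1-yl]-1,2,4,5-tetramethoxybenzene, via alkenylzirconocene chloride 9 (not isolated)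
Conditions: Cp2Zr(H)Cl (1.6 equiv), THF, rt → 50 °C; then I2 (titrated), THF, −20 → 0 °C
Reagents that add atoms: iodine, II
Why: Syn hydrozirconation of the internal alkyne; with an excess of the hydride the regioisomeric alkenylzirconiums equilibrate towards the less hindered one, with zirconium on the methyl-bearing carbon. Iodinolysis with retention then gives the E iodide, in which the C3' methyl is cis to C1'.

Step 5
Reactants: 4 (1R,2R)-1-ethenyl-1,2,3-trimethylcyclohex-3-ene; 10 3-[(2E)-3-iodobut-2-en-1-yl]-1,2,4,5-tetramethoxybenzene
Product: 12 3-{(2E)-3-methyl-5-[(1R,2S)-1,2,3-trimethylcyclohex-3-en-1-yl]pent-2-en-1-yl}-1,2,4,5-tetramethoxybenzene, via B-alkyl-9-BBN borane 11 (not isolated)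
Conditions: 9-BBN, THF, 0 °C → rt; then 10, Pd(dppf)Cl2 (5 mol%), AsPh3 (10 mol%), Cs2CO3, DMF/H2O, rt
Reagents that add atoms: none
Why: 9-BBN adds only to the monosubstituted vinyl group, at its terminus, and leaves the trisubstituted ring olefin alone. The B-alkyl Suzuki–Miyaura coupling of the primary alkylborane with the alkenyl iodide forms C3'–C4' with retention of the olefin geometry. No stereocentre is touched.

Step 6
Reactants: 12 3-{(2E)-3-methyl-5-[(1R,2S)-1,2,3-trimethylcyclohex-3-en-1-yl]pent-2-en-1-yl}-1,2,4,5-tetramethoxybenzene
Product: 13 2,5-dimethoxy-3-{(2E)-3-methyl-5-[(1R,2S)-1,2,3-trimethylcyclohex-3-en-1-yl]pent-2-en-1-yl}cyclohexa-2,5-diene-1,4-dione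
Conditions: (NH4)2Ce(NO3)6 (2.5 equiv), MeCN/H2O 2:1, 0 °C, short reaction time
Reagents that add atoms: water, O
Why: Oxidative demethylation of a para-dimethoxyarene by two one-electron oxidations with tetravalent cerium, attack of water on the radical cation and loss of two molecules of methanol. Both para pairs of methoxy groups are equivalent by the mirror plane of the aryl group, so one para-quinone should form. Isolated trisubstituted olefins are tolerated under these conditions, as in prenylquinone chemistry.

Step 7
Reactants: 13 2,5-dimethoxy-3-{(2E)-3-methyl-5-[(1R,2S)-1,2,3-trimethylcyclohex-3-en-1-yl]pent-2-en-1-yl}cyclohexa-2,5-diene-1,4-dione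
Product: 14 metachromin C, 2-hydroxy-5-methoxy-3-{(2E)-3-methyl-5-[(1R,2S)-1,2,3-trimethylcyclohex-3-en-1-yl]pent-2-en-1-yl}cyclohexa-2,5-diene-1,4-dione
Conditions: KOH (1 M aq.), MeOH, rt; then 1 M HCl
Reagents that add atoms: potassium hydroxide, [K+].[OH-]
Why: Saponification of a vinylogous ester by addition–elimination at the ring carbon. The C2 methoxy group, squeezed between the C1 carbonyl and the side chain, is twisted out of conjugation and is the more electrophilic one, so it should be replaced first. The product forms as a vinylogous carboxylate, which should shut down a second hydrolysis; acidification gives 14.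

## Compound list

1 | (E)-3-methylpenta-1,3-diene | C/C=C(\C)C=C | starting material
2 | methacrolein (2-methylprop-2-enal) | CC(=C)C=O | starting material
3 | (1S,2R)-1,2,3-trimethylcyclohex-3-ene-1-carbaldehyde | O=C[C@@]1(C)CCC=C(C)[C@H]1C | intermediate
4 | (1R,2R)-1-ethenyl-1,2,3-trimethylcyclohex-3-ene (ring numbered as in 3; systematic name (5R,6R)-5-ethenyl-1,5,6-trimethylcyclohex-1-ene) | C=C[C@@]1(C)CCC=C(C)[C@H]1C | intermediate
5 | 1,2,4,5-tetramethoxybenzene | COc1cc(OC)c(OC)cc1OC | starting material
6 | 1-bromobut-2-yne | CC#CCBr | starting material
7 | (2,3,5,6-tetramethoxyphenyl)lithium | [Li]c1c(OC)c(OC)cc(OC)c1OC | intermediate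
8 | 3-(but-2-yn-1-yl)-1,2,4,5-tetramethoxybenzene | CC#CCc1c(OC)c(OC)cc(OC)c1OC | intermediate
9 | chlorobis(cyclopentadienyl)[(2E)-4-(2,3,5,6-tetramethoxyphenyl)but-2-en-2-yl]zirconium (cyclopentadienyl rings written σ-bonded in the string) | C/C(=C\Cc1c(OC)c(OC)cc(OC)c1OC)[Zr](Cl)(C1C=CC=C1)C1C=CC=C1 | intermediate
10 | 3-[(2E)-3-iodobut-2-en-1-yl]-1,2,4,5-tetramethoxybenzene | C/C(I)=C\Cc1c(OC)c(OC)cc(OC)c1OC | intermediate
11 | 9-{2-[(1S,2S)-1,2,3-trimethylcyclohex-3-en-1-yl]ethyl}-9-borabicyclo[3.3.1]nonane | B1(C2CCCC1CCC2)CC[C@@]1(C)CCC=C(C)[C@H]1C | intermediate
12 | 3-{(2E)-3-methyl-5-[(1R,2S)-1,2,3-trimethylcyclohex-3-en-1-yl]pent-2-en-1-yl}-1,2,4,5-tetramethoxybenzene | COc1cc(OC)c(OC)c(C/C=C(\C)CC[C@@]2(C)CCC=C(C)[C@H]2C)c1OC | intermediate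
13 | 2,5-dimethoxy-3-{(2E)-3-methyl-5-[(1R,2S)-1,2,3-trimethylcyclohex-3-en-1-yl]pent-2-en-1-yl}cyclohexa-2,5-diene-1,4-dione | COC1=CC(=O)C(OC)=C(C/C=C(\C)CC[C@@]2(C)CCC=C(C)[C@H]2C)C1=O | intermediate
14 | metachromin C, 2-hydroxy-5-methoxy-3-{(2E)-3-methyl-5-[(1R,2S)-1,2,3-trimethylcyclohex-3-en-1-yl]pent-2-en-1-yl}cyclohexa-2,5-diene-1,4-dione | COC1=CC(=O)C(O)=C(C/C=C(\C)CC[C@@]2(C)CCC=C(C)[C@H]2C)C1=O | target

## Step count and risk

Total step count: 7 (steps 1–7). Longest linear sequence: 5 steps (1, 2, 5, 6, 7 from 1 and 2; equally 3, 4, 5, 6, 7 from 5).

Least certain steps: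

Step 1 (key step). The most likely failure is loss of regiocontrol: the two methyl groups of the diene direct in opposite senses, and in a strongly asynchronous, catalysed transition state the internal methyl gains weight. Incomplete endo and facial selectivity are also possible for a diene that has not been matched to this catalyst class, and the isomeric adducts are volatile and similar in polarity, so they would be hard to separate. The fallback sets out from 2 and comes back to the route at 4. The diene is replaced by triisopropyl{[(3E)-3-methylpenta-1,3-dien-2-yl]oxy}silane F1, made from commercial (E)-3-methylpent-3-en-2-one by kinetic enolisation and silylation. Its oxygen sits on the diene carbon that becomes C4'' and makes the unsubstituted terminus by far the most nucleophilic, so regiochemistry is no longer a contest between two methyl groups. Cycloaddition with 2 under the same catalyst should give (1S,2R)-1,2,3-trimethyl-4-[(triisopropylsilyl)oxy]cyclohex-3-ene-1-carbaldehyde F2. Wittig methylenation gives {[(3S,4R)-4-ethenyl-2,3,4-trimethylcyclohex-1-en-1-yl]oxy}triisopropylsilane F3. CsF and PhNTf2 in DME convert the silyl enol ether regiospecifically into (3S,4R)-4-ethenyl-2,3,4-trimethylcyclohex-1-en-1-yl trifluoromethanesulfonate F4. Reduction of the enol triflate with formate under palladium catalysis (Pd(OAc)2, PPh3, Bu3N, HCO2H, DMF) replaces the triflate by hydrogen and gives 4. The price is three extra steps for a temporary oxygen substituent.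

Step 3. The likely failure is competing SN2' attack of the aryllithium at the methyl-bearing alkyne carbon (allene formation), together with bromine–lithium exchange. The fallback sets out from 5 and comes back at 8, with the polarity of the bond formation inverted so that no propargyl/allenyl ambiguity exists. Blanc chloromethylation of 5 (paraformaldehyde, HCl, AcOH, limited conversion) gives 3-(chloromethyl)-1,2,4,5-tetramethoxybenzene F5. Coupling of this benzylic chloride with CH3C≡CMgBr under CuBr·SMe2 catalysis in THF gives 8.

Step 4. The likely failure is delivery of zirconium to the wrong alkyne carbon: an ortho methoxy oxygen can coordinate zirconium and stabilise the proximal alkenylzirconium, which would put the iodine on C2'. Partial iodination of the electron-rich ring is a second possibility. The fallback sets out from 4 (and from 5 through F5), comes back at 12, and bypasses 8 to 11. It moves the hydrometalation problem to a terminal alkyne, where methylmetalation is unambiguous.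
- Hydroboration–oxidation of 4 (9-BBN; NaOH, H2O2) gives 2-[(1R,2S)-1,2,3-trimethylcyclohex-3-en-1-yl]ethan-1-ol F6.
- PPh3, I2 and imidazole give (1R,2S)-1-(2-iodoethyl)-1,2,3-trimethylcyclohex-3-ene F7.
- Displacement with LiC≡CH·H2NCH2CH2NH2 in DMSO gives 4-[(1R,2S)-1,2,3-trimethylcyclohex-3-en-1-yl]but-1-yne F8.
- Zirconium-catalysed syn methylalumination (AlMe3, Cp2ZrCl2 cat., CH2Cl2) gives dimethyl{(1E)-2-methyl-4-[(1R,2S)-1,2,3-trimethylcyclohex-3-en-1-yl]but-1-en-1-yl}alumane F9.
- F9 is coupled in the same flask with the benzylic chloride F5 under Pd(PPh3)4 catalysis to give 12, with the C3' methyl cis to C1'.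

Step 7. The likely failure is hydrolysis at the wrong methoxy group (C5, the less hindered position) or at both, and slow base-induced degradation of the quinone. The fallback sets out from 13 and comes back at 14. Exhaustive hydrolysis (aq. NaOH, dioxane, 50 °C, then HCl) gives 2,5-dihydroxy-3-{(2E)-3-methyl-5-[(1R,2S)-1,2,3-trimethylcyclohex-3-en-1-yl]pent-2-en-1-yl}cyclohexa-2,5-diene-1,4-dione F10. Acid-catalysed mono-etherification of this vinylogous diacid (MeOH, cat. TsOH, rt, stopped at the mono-ether) should take place at the unhindered C5 position, remote from the side chain, and give 14. The acid is kept mild because the C2 hydroxyl can cyclise onto the C2'=C3' olefin.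

## Further compounds

F1 | step 1 | triisopropyl{[(3E)-3-methylpenta-1,3-dien-2-yl]oxy}silane | C/C=C(\C)C(=C)O[Si](C(C)C)(C(C)C)C(C)C
F2 | step 1 | (1S,2R)-1,2,3-trimethyl-4-[(triisopropylsilyl)oxy]cyclohex-3-ene-1-carbaldehyde | O=C[C@@]1(C)CCC(O[Si](C(C)C)(C(C)C)C(C)C)=C(C)[C@H]1C
F3 | step 1 | {[(3S,4R)-4-ethenyl-2,3,4-trimethylcyclohex-1-en-1-yl]oxy}triisopropylsilane | C=C[C@@]1(C)CCC(O[Si](C(C)C)(C(C)C)C(C)C)=C(C)[C@H]1C
F4 | step 1 | (3S,4R)-4-ethenyl-2,3,4-trimethylcyclohex-1-en-1-yl trifluoromethanesulfonate | C=C[C@@]1(C)CCC(OS(=O)(=O)C(F)(F)F)=C(C)[C@H]1C
F5 | step 3 | 3-(chloromethyl)-1,2,4,5-tetramethoxybenzene | ClCc1c(OC)c(OC)cc(OC)c1OC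
F6 | step 4 | 2-[(1R,2S)-1,2,3-trimethylcyclohex-3-en-1-yl]ethan-1-ol | OCC[C@@]1(C)CCC=C(C)[C@H]1C
F7 | step 4 | (1R,2S)-1-(2-iodoethyl)-1,2,3-trimethylcyclohex-3-ene | ICC[C@@]1(C)CCC=C(C)[C@H]1C
F8 | step 4 | 4-[(1R,2S)-1,2,3-trimethylcyclohex-3-en-1-yl]but-1-yne | C#CCC[C@@]1(C)CCC=C(C)[C@H]1C
F9 | step 4 | dimethyl{(1E)-2-methyl-4-[(1R,2S)-1,2,3-trimethylcyclohex-3-en-1-yl]but-1-en-1-yl}alumane | C/C(CC[C@@]1(C)CCC=C(C)[C@H]1C)=C\[Al](C)C
F10 | step 7 | 2,5-dihydroxy-3-{(2E)-3-methyl-5-[(1R,2S)-1,2,3-trimethylcyclohex-3-en-1-yl]pent-2-en-1-yl}cyclohexa-2,5-diene-1,4-dione | OC1=CC(=O)C(O)=C(C/C=C(\C)CC[C@@]2(C)CCC=C(C)[C@H]2C)C1=O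
A1 | alternative 1 | (2E)-1-bromo-3-methyl-5-[(1R,2S)-1,2,3-trimethylcyclohex-3-en-1-yl]pent-2-ene | BrC/C=C(\C)CC[C@@]1(C)CCC=C(C)[C@H]1C
A2 | alternative 1 | (2S,3R)-3-(but-3-en-1-yl)-2,3-dimethylcyclohexan-1-one | C=CCC[C@@]1(C)CCCC(=O)[C@H]1C
A3 | alternative 2 | 3-tert-butoxy-4-{(2E)-3-methyl-5-[(1R,2S)-1,2,3-trimethylcyclohex-3-en-1-yl]pent-2-en-1-yl}cyclobut-3-ene-1,2-dione | CC(C)(C)OC1=C(C/C=C(\C)CC[C@@]2(C)CCC=C(C)[C@H]2C)C(=O)C1=O
A4 | alternative 2 | 3-tert-butoxy-4-hydroxy-4-[(Z)-2-methoxyethenyl]-2-{(2E)-3-methyl-5-[(1R,2S)-1,2,3-trimethylcyclohex-3-en-1-yl]pent-2-en-1-yl}cyclobut-2-en-1-one (both epimers at the carbinol carbon) | CO/C=C\C1(O)C(OC(C)(C)C)=C(C/C=C(\C)CC[C@@]2(C)CCC=C(C)[C@H]2C)C1=O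
A5 | alternative 3 | (6R)-6-[(2E)-but-2-en-2-yl]-3-methyloxan-2-one (either configuration at C3) | C/C=C(\C)[C@H]1CCC(C)C(=O)O1
A6 | alternative 3 | (1S,2R)-1,2,3-trimethylcyclohex-3-ene-1-carboxylic acid | OC(=O)[C@@]1(C)CCC=C(C)[C@H]1C
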